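In the blue run the left-handed substrate had lost 20 percentage points by the last reading, more than the 3.6 points of the right-handed substrate, so the left-handed share of the loss was 84.7%.

the same everywhere: left-handed substrate 0.25 M; right-handed substrate 0.25 M; free catalyst 20 mM
- blue: coupling partner 0.20 M; protic impurity 0.50 M; run made earlier
- oak: coupling partner 0.200 M; protic impurity 0.250 M; time 20 min
- ash: coupling partner 0.200 M; protic impurity 0.250 M; time 5.0 min

blue run (percent of the left-handed substrate and right-handed substrate together charged)

| time / s | right-handed substrate / % | left-handed substrate / % |
|---|---|---|
| 10.0 | 48.7 | 46.1 |
| 15.0 | 48.4 | 44.4 |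
| 25.0 | 47.8 | 41.0 |
| 40.0 | 47.6 | 37.4 |
| 80.0 | 47.7 | 34.3 |
| 120 | 46.4 | 30.1 |

(standard deviation of a reading: 0.5 percentage points)

- free catalyst is single-handed; left-handed substrate and right-handed substrate are mirror images of each other, charged as a racemate, each of them at the stated concentration
- reactions considered so far: free catalyst + right-handed substrate <-> catalyst intermediate B; coupling partner + catalyst intermediate A -> free catalyst + left-handed product; coupling partner + catalyst intermediate B -> free catalyst + right-handed product; coupling partner <-> dormant form; free catalyst + left-handed substrate <-> catalyst intermediate A; coupling partner + protic impurity -> quenched reagent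
- an excess is the difference of the two amounts in percent of their sum
- an excess is below zero if the other one leads
- no earlier run changes the charge of protic impurity; that part of a forecast is a guess

1. which one finishes higher in excess of right-handed substrate over left-handed substrate among what is left of the two ("neither" within 2 percentage points) (oak / ash / neither)
2. excess of right-handed substrate over left-handed substrate among what is left of the two at the end, oak
3. excess of right-handed substrate over left-handed substrate among what is left of the two at the end, ash

I followed one molecule of coupling partner, the limiting reagent, which ends in product or is lost. The rungs came from blue. First, by 10.0 s, the catalyst loaded. Next, the loss slowed from 1.63 mM s⁻¹ to 0.531 mM s⁻¹. Taking the rate proportional to [coupling partner], I read its lifetime from the two windows: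

lifetime = 49.0 s, leaving 8.63% at the last reading.

Counting the whole catalyst charge as bound, I took the rest of the lost substrate as product:

product share = 53.4% of the coupling partner used

The odds of reaching product against being lost were then 1.14. As a guess, I let every loss scale with [protic impurity]. At half the blue charge, this gave:

oak odds = 2.29, product = 139 mM, excess = 32.4%

The final rung, in oak and ash, was the end of the coupling partner. Its lifetime became 63.9 s, shorter than ash's 5.0 min. By this reckoning ash kept 0.912% of its coupling partner and trailed oak by 0.38 points, inside the margin, so I expected neither to lead.

The forecast said oak, with 37% for oak and 32% for ash, reading the tail as “coupling partner parked in the dormant form”.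

The flask gave 29.6% for oak and 28.8% for ash, so neither. In oak, free catalyst stood at 26.1% of its charge, where I had counted none free. Oak's odds, product against quenched reagent plus dormant form, came to 2.25, against my 2.29.

    free catalyst + right-handed substrate ⇌ catalyst intermediate B (K = 6.60 L mol⁻¹, k = 15.0 L mol⁻¹ s⁻¹)
    coupling partner + catalyst intermediate A → free catalyst + left-handed product (k = 1.00 L mol⁻¹ s⁻¹)
    coupling partner + catalyst intermediate B → free catalyst + right-handed product (k = 0.170 L mol⁻¹ s⁻¹)
    coupling partner ⇌ dormant form (K = 38.0, k = 0.00130 s⁻¹)
    free catalyst + left-handed substrate ⇌ catalyst intermediate A (K = 11.0 L mol⁻¹, k = 15.0 L mol⁻¹ s⁻¹)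
    coupling partner + protic impurity → quenched reagent (k = 0.0130 L mol⁻¹ s⁻¹)

For a neighbouring flask, ash with 0.62 M of protic impurity, my odds become 0.922, which gives 96.0 mM of product and an excess of 20.9%. The computed flask gave 21.3%.

(Readings and results are calculated for an exercise, and the scatter is random.)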